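The tetramer is cut at its three interflavan C4–C8 bonds into three units taken from (+)-catechin and one made de novo, the second from the chain top. Its ring C (O1, C2, C3, C4, C4a, C8a) is closed in one operation by an oxa-Povarov annulation that exploits C2 as the benzylic carbon between O1 and ring B and C4a as the nucleophilic ortho carbon of phloroglucinol-type ring A: the O-aryl oxocarbenium ion C4a=C8a–O1+=C2 takes up the alkene (future C3=C4) of a twofold-symmetric, hydrobenzoin-derived 1,4-dioxene, forming C2–C3 and C4–C4a. The new dioxane acts as stereocontroller, O3 protecting group and C4 leaving group, and is erased by the final hydrogenolysis.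

Key step: step 10

Remark on the chemistry: the facial sense exerted by the auxiliary is assigned from an axial-attack model and the choice of (R,R)-hydrobenzoin rests on it; the C4 configuration of the ethoxyethyl ethers and of the annulation product is immaterial, because C4 is ionized in the couplings.

Step 1
Reactants: 1 (+)-catechin
Product: 2 5,7,3′,4′-tetra-O-benzyl-(+)-catechin
Conditions: BnBr (excess), K2CO3, DMF, 0 °C to rt
Reagents that add atoms: benzyl bromide, BrCc1ccccc1
Why: Williamson etherification with carbonate base should alkylate only the four phenols and leave the secondary hydroxyl on C3 and both stereocentres untouched.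

Step 2
Reactants: 2 tetra-O-benzyl-(+)-catechin
Product: 3 (2R,3S,4S)-5,7-bis(benzyloxy)-2-[3,4-bis(benzyloxy)phenyl]-4-(2-ethoxyethoxy)chroman-3-ol
Conditions: DDQ, 2-ethoxyethanol (excess), CH2Cl2, rt
Reagents that add atoms: 2-ethoxyethanol, CCOCCO
Why: DDQ abstracts the benzylic C4 hydride (oxidative C–H functionalization) to give the ring-A-stabilised cation, which the alcohol should trap mainly cis to O3.

Step 3
Reactants: 3 the ethoxyethyl ether alcohol
Product: 4 (2R,3S,4S)-5,7-bis(benzyloxy)-2-[3,4-bis(benzyloxy)phenyl]-4-(2-ethoxyethoxy)chroman-3-yl acetate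
Conditions: Ac2O, pyridine, DMAP (cat.), rt
Reagents that add atoms: acetic anhydride, CC(=O)OC(C)=O
Why: DMAP-catalysed acylation of the only free hydroxyl installs the participating group needed for the 3,4-trans couplings with this electrophile.

Step 4
Reactants: 4 the acetate electrophile; 2 tetra-O-benzyl-(+)-catechin
Product: 5 3-O-acetyl-octa-O-benzylprocyanidin B3 (acetate on the upper unit)
Conditions: TMSOTf (50 mol%), fourfold excess of the benzylated catechin, CH2Cl2, −78 °C
Reagents that add atoms: none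
Why: Lewis-acid ionization at C4 gives a benzylic cation bridged by the acetate on the face cis to O3, so Friedel–Crafts attack by C8 of the nucleophile should form the 3,4-trans (4α→8) bond, while the excess of nucleophile suppresses oligomerization.

Step 5
Reactants: 6 (R,R)-hydrobenzoin; 7 tert-butyl bromoacetate
Product: 9 (5R,6R)-5,6-diphenyl-1,4-dioxan-2-one, via hydroxy ester 8 (not isolated)
Conditions: NaH (one equiv), THF, 0 °C to rt; then TsOH·H2O (cat.), toluene, reflux
Reagents that add atoms: none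
Why: Williamson mono-O-alkylation of the twofold-symmetric diol followed by acid-catalysed lactonization to the six-membered ring, with both stereocentres untouched.

Step 6
Reactants: 9 the diphenyldioxanone
Product: 10 (5R,6R)-5,6-diphenyl-1,4-dioxan-2-ol (anomer mixture)
Conditions: i-Bu2AlH, CH2Cl2, −78 °C; aq. potassium sodium tartrate
Reagents that add atoms: none
Why: Partial reduction of a lactone stops at the tetrahedral aluminium hemiacetal at −78 °C and gives the lactol on work-up.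

Step 7
Reactants: 10 the lactol
Product: 12 (2R,3R)-2,3-diphenyl-2,3-dihydro-1,4-dioxine, via lactol mesylate 11 (not isolated)
Conditions: MsCl, Et3N (excess), CH2Cl2, −30 °C to reflux
Reagents that add atoms: none
Why: Sulfonylation of the hemiacetal hydroxyl and base-mediated elimination through the ring oxocarbenium ion is the standard lactol-to-cyclic-enol-ether (glycal-type) dehydration and does not touch the CHPh centres.

Step 8
Reactants: 13 protocatechualdehyde dibenzyl ether
Product: 14 1,2-bis(benzyloxy)-4-(dimethoxymethyl)benzene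
Conditions: HC(OMe)3, TsOH·H2O (cat.), MeOH, rt; Et3N quench
Reagents that add atoms: trimethyl orthoformate, COC(OC)OC
Why: Acid-catalysed acetalization driven by the orthoformate as dehydrating agent.

Step 9
Reactants: 14 the dimethyl acetal; 15 phloroglucinol dibenzyl ether
Product: 17 1,3-bis(benzyloxy)-5-{[3,4-bis(benzyloxy)phenyl](methoxy)methoxy}benzene (racemic), via α-chloro ether 16 (not isolated)
Conditions: AcCl, CH2Cl2, 0 °C, evaporate; then the phenol, NaH, THF/DMF, −30 to 0 °C; chromatography on Et3N-deactivated silica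
Reagents that add atoms: none
Why: Acetal/acyl chloride exchange gives the α-chloro ether, which O-alkylates the sodium phenoxide in an SN1-type Williamson reaction as in MOM ether formation; the acetal stereocentre becomes planar in the next step, so the racemate serves.

Step 10
Reactants: 17 the mixed O-aryl O-methyl acetal; 12 the (R,R)-diphenyldioxene
Product: 20 (2R,3S,4S)-5,7-bis(benzyloxy)-2-[3,4-bis(benzyloxy)phenyl]flavan-3,4-diol 3,4-O-[(1R,2R)-1,2-diphenylethane-1,2-diyl] ether (cis-fused 1,4-dioxane), via O-aryl oxocarbenium triflate 18 (not isolated), via dioxanyl oxocarbenium triflate 19 (not isolated)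
Conditions: TMSOTf (25 mol%), slight excess of the dioxene, MS 5A, CH2Cl2, −78 °C; Et3N quench
Reagents that add atoms: none
Why: TMSOTf silylates the more basic methoxy oxygen of the acetal and expels it to give the (E)-O-aryl oxocarbenium ion, whose carbon is attacked by an enol ether carbon of the dioxene (C2–C3 bond) to give the dioxanyl oxocarbenium ion, which the ortho carbon of the aryloxy ring captures in a Friedel–Crafts reaction (C4–C4a bond), the released proton regenerating the promoter. The closest known reaction type is the oxa-Povarov reaction, the formal [4+2] annulation of aryl-acetal-derived 2-oxadiene cations with alkenes, together with the Povarov reaction of cyclic enol ethers. Ring C closes by 6-exo-trig attack of the arene on the C4=O+ bond, and the dioxane is expected to become cis-fused as in Povarov adducts of cyclic enol ethers, because the tethered arene adds to C4 on the face of its own tether (the C4 centre is ionized again in the following coupling). C3 is set by the auxiliary: the dioxene should react in the half-chair that places both phenyl groups pseudo-equatorial and bond axially on the face anti to the phenyl of the CHPh carbon joined to the reacting carbon through oxygen, which for the (R,R)-dioxene is taken to correspond to 3S. C2 follows from the exo arrangement, in which the CHPh–CHPh bridge is turned away from ring A and its benzyloxy group on C5, giving the 2,3-trans (2R) relationship, which is also the more stable diequatorial one. Regioselectivity is not at stake, since the two alkene carbons of the dioxene are homotopic and the two ortho positions of the aryloxy ring are equivalent; the step needs exo and facial selectivity and a product that survives the acid, for which the bulky auxiliary, the substoichiometric promoter and −78 °C are chosen.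

Step 11
Reactants: 20 the dioxane-fused flavan; 5 the dimer monoacetate
Product: 21 protected trimer bearing the opened auxiliary as a hydroxy ether on O3 of the top unit
Conditions: TMSOTf (30 mol%), threefold excess of the dimer, CH2Cl2, −78 to −40 °C; aq. NaHCO3
Reagents that add atoms: none
Why: The Lewis acid silylates the benzylic dioxane oxygen on C4 and opens the ring to the ring-A-stabilised C4 cation, which C8 of the upper unit of the dimer should attack (Friedel–Crafts) anti to the bulky O3 substituent to give the 3,4-trans bond; proton and silyl exchange return the promoter, and the opened auxiliary stays on O3 as a benzyl-type protecting group, so the step is a net addition.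

Step 12
Reactants: 21 the protected trimer; 4 the acetate electrophile
Product: 22 protected tetramer diacetate bearing the auxiliary ether on O3 of the second unit
Conditions: TMSOTf (30 mol%), slow addition of a slight excess of the electrophile, CH2Cl2, −78 °C
Reagents that add atoms: none
Why: Same acetoxonium-directed Friedel–Crafts coupling as in the dimer synthesis; C8 of the top unit of the trimer is the only aromatic CH flanked by O1 and a single benzyloxy group, so the 4α→8 bond should form there with 3,4-trans selectivity, and slow addition limits self-condensation of the electrophile.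

Step 13
Reactants: 22 the protected tetramer diacetate
Product: 23 protected tetramer triol bearing the auxiliary ether on O3 of the second unit
Conditions: NaOMe (cat.), MeOH/THF, rt to 40 °C
Reagents that add atoms: none
Why: Zemplén transesterification removes both secondary acetates without touching ethers or stereocentres.

Step 14
Reactants: 23 the protected tetramer triol
Product: 24 catechin-(4α→8)-catechin-(4α→8)-catechin-(4α→8)-catechin (target)
Conditions: H2 (balloon), Pd(OH)2/C, THF/MeOH/H2O, rt; filtration, lyophilization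
Reagents that add atoms: none
Why: Hydrogenolysis should cleave the sixteen aryl benzyl ethers and the benzylic O3–CH(Ph) bond of the auxiliary, while the interflavan C4–C8 bonds and the C2–O1 bonds are expected to survive at ambient pressure and room temperature.

Compound list
1 | (+)-catechin, (2R,3S)-2-(3,4-dihydroxyphenyl)chromane-3,5,7-triol | Oc1cc(O)c2c(c1)O[C@H](c1ccc(O)c(O)c1)[C@@H](O)C2 | starting material
2 | 5,7,3′,4′-tetra-O-benzyl-(+)-catechin | C(c1ccccc1)Oc1cc(OCc2ccccc2)c2c(c1)O[C@H](c1ccc(OCc3ccccc3)c(OCc3ccccc3)c1)[C@@H](O)C2 | intermediate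
3 | (2R,3S,4S)-5,7-bis(benzyloxy)-2-[3,4-bis(benzyloxy)phenyl]-4-(2-ethoxyethoxy)chroman-3-ol | C(c1ccccc1)Oc1cc(OCc2ccccc2)c2c(c1)O[C@H](c1ccc(OCc3ccccc3)c(OCc3ccccc3)c1)[C@@H](O)[C@H]2OCCOCC | intermediate
4 | (2R,3S,4S)-5,7-bis(benzyloxy)-2-[3,4-bis(benzyloxy)phenyl]-4-(2-ethoxyethoxy)chroman-3-yl acetate | C(c1ccccc1)Oc1cc(OCc2ccccc2)c2c(c1)O[C@H](c1ccc(OCc3ccccc3)c(OCc3ccccc3)c1)[C@@H](OC(C)=O)[C@H]2OCCOCC | intermediate
5 | 3-O-acetyl-octa-O-benzylprocyanidin B3, i.e. [3-O-acetyl-5,7,3′,4′-tetra-O-benzylcatechin]-(4α→8)-[5,7,3′,4′-tetra-O-benzylcatechin] | C(c1ccccc1)Oc1cc(OCc2ccccc2)c2c(c1)O[C@H](c1ccc(OCc3ccccc3)c(OCc3ccccc3)c1)[C@@H](OC(C)=O)[C@@H]2c1c(OCc2ccccc2)cc(OCc2ccccc2)c2c1O[C@H](c1ccc(OCc3ccccc3)c(OCc3ccccc3)c1)[C@@H](O)C2 | intermediate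
6 | (1R,2R)-1,2-diphenylethane-1,2-diol, (R,R)-hydrobenzoin | O[C@H](c1ccccc1)[C@H](O)c1ccccc1 | starting material
7 | tert-butyl bromoacetate | BrCC(=O)OC(C)(C)C | starting material
8 | tert-butyl 2-[(1R,2R)-2-hydroxy-1,2-diphenylethoxy]acetate | O[C@H](c1ccccc1)[C@H](OCC(=O)OC(C)(C)C)c1ccccc1 | intermediate (not isolated)
9 | (5R,6R)-5,6-diphenyl-1,4-dioxan-2-one | O=C1CO[C@H](c2ccccc2)[C@H](O1)c1ccccc1 | intermediate
10 | (5R,6R)-5,6-diphenyl-1,4-dioxan-2-ol (anomer mixture) | OC1CO[C@H](c2ccccc2)[C@H](O1)c1ccccc1 | intermediate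
11 | (5R,6R)-5,6-diphenyl-1,4-dioxan-2-yl methanesulfonate | CS(=O)(=O)OC1CO[C@H](c2ccccc2)[C@H](O1)c1ccccc1 | intermediate (not isolated)
12 | (2R,3R)-2,3-diphenyl-2,3-dihydro-1,4-dioxine | C1=CO[C@H](c2ccccc2)[C@H](O1)c1ccccc1 | intermediate
13 | 3,4-bis(benzyloxy)benzaldehyde (protocatechualdehyde dibenzyl ether) | O=Cc1ccc(OCc2ccccc2)c(OCc2ccccc2)c1 | starting material
14 | 1,2-bis(benzyloxy)-4-(dimethoxymethyl)benzene | COC(OC)c1ccc(OCc2ccccc2)c(OCc2ccccc2)c1 | intermediate
15 | 3,5-bis(benzyloxy)phenol (phloroglucinol dibenzyl ether) | Oc1cc(OCc2ccccc2)cc(OCc2ccccc2)c1 | starting material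
16 | 1,2-bis(benzyloxy)-4-[chloro(methoxy)methyl]benzene | COC(Cl)c1ccc(OCc2ccccc2)c(OCc2ccccc2)c1 | intermediate (not isolated)
17 | 1,3-bis(benzyloxy)-5-{[3,4-bis(benzyloxy)phenyl](methoxy)methoxy}benzene (racemic) | COC(Oc1cc(OCc2ccccc2)cc(OCc2ccccc2)c1)c1ccc(OCc2ccccc2)c(OCc2ccccc2)c1 | intermediate
18 | (E)-O-[3,5-bis(benzyloxy)phenyl] oxocarbenium triflate of 3,4-bis(benzyloxy)benzaldehyde | C(c1ccccc1)Oc1cc(OCc2ccccc2)cc(c1)/[O+]=C/c1ccc(OCc2ccccc2)c(OCc2ccccc2)c1.[O-]S(=O)(=O)C(F)(F)F | intermediate (not isolated)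
19 | dioxanyl oxocarbenium triflate after C2–C3 bond formation (C4=O+ within the diphenyldioxane ring, configured as in the annulation product) | C(c1ccccc1)Oc1cc(OCc2ccccc2)cc(c1)O[C@H](c1ccc(OCc2ccccc2)c(OCc2ccccc2)c1)[C@H]1O[C@H](c2ccccc2)[C@@H](c2ccccc2)[O+]=C1.[O-]S(=O)(=O)C(F)(F)F | intermediate (not isolated)
20 | (2R,3S,4S)-5,7-bis(benzyloxy)-2-[3,4-bis(benzyloxy)phenyl]flavan-3,4-diol 3,4-O-[(1R,2R)-1,2-diphenylethane-1,2-diyl] ether (cis-fused dioxane) | C(c1ccccc1)Oc1cc(OCc2ccccc2)c2c(c1)O[C@H](c1ccc(OCc3ccccc3)c(OCc3ccccc3)c1)[C@H]3O[C@H](c4ccccc4)[C@@H](c4ccccc4)O[C@@H]23 | intermediate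
21 | protected trimer: [3-O-((1R,2R)-2-hydroxy-1,2-diphenylethyl)-tetra-O-benzylcatechin]-(4α→8)-[3-O-acetyl-tetra-O-benzylcatechin]-(4α→8)-[tetra-O-benzylcatechin] | C(c1ccccc1)Oc1cc(OCc2ccccc2)c2c(c1)O[C@H](c1ccc(OCc3ccccc3)c(OCc3ccccc3)c1)[C@@H](O[C@H](c1ccccc1)[C@H](O)c1ccccc1)[C@@H]2c1c(OCc2ccccc2)cc(OCc2ccccc2)c2c1O[C@H](c1ccc(OCc3ccccc3)c(OCc3ccccc3)c1)[C@@H](OC(C)=O)[C@@H]2c1c(OCc2ccccc2)cc(OCc2ccccc2)c2c1O[C@H](c1ccc(OCc3ccccc3)c(OCc3ccccc3)c1)[C@@H](O)C2 | intermediate
22 | protected tetramer diacetate: [3-O-acetyl-tetra-O-benzylcatechin]-(4α→8)-[3-O-((1R,2R)-2-hydroxy-1,2-diphenylethyl)-tetra-O-benzylcatechin]-(4α→8)-[3-O-acetyl-tetra-O-benzylcatechin]-(4α→8)-[tetra-O-benzylcatechin] | C(c1ccccc1)Oc1cc(OCc2ccccc2)c2c(c1)O[C@H](c1ccc(OCc3ccccc3)c(OCc3ccccc3)c1)[C@@H](OC(C)=O)[C@@H]2c1c(OCc2ccccc2)cc(OCc2ccccc2)c2c1O[C@H](c1ccc(OCc3ccccc3)c(OCc3ccccc3)c1)[C@@H](O[C@H](c1ccccc1)[C@H](O)c1ccccc1)[C@@H]2c1c(OCc2ccccc2)cc(OCc2ccccc2)c2c1O[C@H](c1ccc(OCc3ccccc3)c(OCc3ccccc3)c1)[C@@H](OC(C)=O)[C@@H]2c1c(OCc2ccccc2)cc(OCc2ccccc2)c2c1O[C@H](c1ccc(OCc3ccccc3)c(OCc3ccccc3)c1)[C@@H](O)C2 | intermediate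
23 | protected tetramer triol: free hydroxyl on C3 of the first, third and fourth units, (1R,2R)-2-hydroxy-1,2-diphenylethyl ether on O3 of the second unit, sixteen benzyl ethers | C(c1ccccc1)Oc1cc(OCc2ccccc2)c2c(c1)O[C@H](c1ccc(OCc3ccccc3)c(OCc3ccccc3)c1)[C@@H](O)[C@@H]2c1c(OCc2ccccc2)cc(OCc2ccccc2)c2c1O[C@H](c1ccc(OCc3ccccc3)c(OCc3ccccc3)c1)[C@@H](O[C@H](c1ccccc1)[C@H](O)c1ccccc1)[C@@H]2c1c(OCc2ccccc2)cc(OCc2ccccc2)c2c1O[C@H](c1ccc(OCc3ccccc3)c(OCc3ccccc3)c1)[C@@H](O)[C@@H]2c1c(OCc2ccccc2)cc(OCc2ccccc2)c2c1O[C@H](c1ccc(OCc3ccccc3)c(OCc3ccccc3)c1)[C@@H](O)C2 | intermediate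
24 | catechin-(4α→8)-catechin-(4α→8)-catechin-(4α→8)-catechin | Oc1cc(O)c2c(c1)O[C@H](c1ccc(O)c(O)c1)[C@@H](O)[C@@H]2c1c(O)cc(O)c2c1O[C@H](c1ccc(O)c(O)c1)[C@@H](O)[C@@H]2c1c(O)cc(O)c2c1O[C@H](c1ccc(O)c(O)c1)[C@@H](O)[C@@H]2c1c(O)cc(O)c2c1O[C@H](c1ccc(O)c(O)c1)[C@@H](O)C2 | target

Total step count: 14.
Longest linear sequence: 8 steps (steps 1, 2, 3, 4, 11, 12, 13, 14 from (+)-catechin; equally steps 5, 6, 7, 10, 11, 12, 13, 14 from hydrobenzoin).

Steps most likely to fail

Step 10. The first C–C bond formation may discriminate poorly between exo and endo approach or between the two faces of the dioxene, and the product may re-ionize at C4 under the promoter and oligomerize. Fallback: the second unit is taken from the chiral pool instead of being built. Setting out from 4 and 5, the acetate 4 is coupled with excess 5 (TMSOTf, CH2Cl2, −78 °C) to give the protected trimer diacetate F1. A second coupling of F1 with 4 under the same conditions gives the protected tetramer triacetate F2. Zemplén deacetylation (NaOMe, MeOH/THF) gives hexadeca-O-benzyl tetramer F3, and hydrogenolysis (H2, Pd(OH)2/C) returns to the route at 24.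

Step 11. Re-closure of the tethered oxygen onto the C4 cation may outrun intermolecular capture by the arene, and 3,4-trans selectivity may erode because the O3 ether cannot participate.

Step 12. Self-condensation of electrophile 4 through its own C8 may compete with attack by the hindered trimer, which cannot be used in excess. Fallback: C8 of the electrophile is capped. Setting out from 4, bromination (NBS, CH2Cl2, low temperature) gives the 8-bromo electrophile F4, which can be used in excess with 21 (TMSOTf, CH2Cl2, −78 °C) to give the 8-bromo tetramer diacetate F5. Deacetylation (NaOMe, MeOH/THF) gives the 8-bromo tetramer triol F6, and hydrogenolysis in the presence of Et3N (H2, Pd(OH)2/C) removes the benzyl groups, the auxiliary and the bromine together, rejoining the route at 24.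

Further compounds
F1 | step 10 | protected trimer diacetate: [3-O-acetyl-tetra-O-benzylcatechin]-(4α→8)-[3-O-acetyl-tetra-O-benzylcatechin]-(4α→8)-[tetra-O-benzylcatechin] | C(c1ccccc1)Oc1cc(OCc2ccccc2)c2c(c1)O[C@H](c1ccc(OCc3ccccc3)c(OCc3ccccc3)c1)[C@@H](OC(C)=O)[C@@H]2c1c(OCc2ccccc2)cc(OCc2ccccc2)c2c1O[C@H](c1ccc(OCc3ccccc3)c(OCc3ccccc3)c1)[C@@H](OC(C)=O)[C@@H]2c1c(OCc2ccccc2)cc(OCc2ccccc2)c2c1O[C@H](c1ccc(OCc3ccccc3)c(OCc3ccccc3)c1)[C@@H](O)C2
F2 | step 10 | protected tetramer triacetate (acetates on O3 of the first, second and third units) | C(c1ccccc1)Oc1cc(OCc2ccccc2)c2c(c1)O[C@H](c1ccc(OCc3ccccc3)c(OCc3ccccc3)c1)[C@@H](OC(C)=O)[C@@H]2c1c(OCc2ccccc2)cc(OCc2ccccc2)c2c1O[C@H](c1ccc(OCc3ccccc3)c(OCc3ccccc3)c1)[C@@H](OC(C)=O)[C@@H]2c1c(OCc2ccccc2)cc(OCc2ccccc2)c2c1O[C@H](c1ccc(OCc3ccccc3)c(OCc3ccccc3)c1)[C@@H](OC(C)=O)[C@@H]2c1c(OCc2ccccc2)cc(OCc2ccccc2)c2c1O[C@H](c1ccc(OCc3ccccc3)c(OCc3ccccc3)c1)[C@@H](O)C2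
F3 | step 10 | hexadeca-O-benzyl catechin-(4α→8)-catechin-(4α→8)-catechin-(4α→8)-catechin | C(c1ccccc1)Oc1cc(OCc2ccccc2)c2c(c1)O[C@H](c1ccc(OCc3ccccc3)c(OCc3ccccc3)c1)[C@@H](O)[C@@H]2c1c(OCc2ccccc2)cc(OCc2ccccc2)c2c1O[C@H](c1ccc(OCc3ccccc3)c(OCc3ccccc3)c1)[C@@H](O)[C@@H]2c1c(OCc2ccccc2)cc(OCc2ccccc2)c2c1O[C@H](c1ccc(OCc3ccccc3)c(OCc3ccccc3)c1)[C@@H](O)[C@@H]2c1c(OCc2ccccc2)cc(OCc2ccccc2)c2c1O[C@H](c1ccc(OCc3ccccc3)c(OCc3ccccc3)c1)[C@@H](O)C2
F4 | step 12 | (2R,3S,4S)-5,7-bis(benzyloxy)-2-[3,4-bis(benzyloxy)phenyl]-8-bromo-4-(2-ethoxyethoxy)chroman-3-yl acetate | C(c1ccccc1)Oc1cc(OCc2ccccc2)c2c(c1Br)O[C@H](c1ccc(OCc3ccccc3)c(OCc3ccccc3)c1)[C@@H](OC(C)=O)[C@H]2OCCOCC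
F5 | step 12 | 8-bromo protected tetramer diacetate (bromine on C8 of the first unit, otherwise as the protected tetramer diacetate of the route) | C(c1ccccc1)Oc1cc(OCc2ccccc2)c2c(c1Br)O[C@H](c1ccc(OCc3ccccc3)c(OCc3ccccc3)c1)[C@@H](OC(C)=O)[C@@H]2c1c(OCc2ccccc2)cc(OCc2ccccc2)c2c1O[C@H](c1ccc(OCc3ccccc3)c(OCc3ccccc3)c1)[C@@H](O[C@H](c1ccccc1)[C@H](O)c1ccccc1)[C@@H]2c1c(OCc2ccccc2)cc(OCc2ccccc2)c2c1O[C@H](c1ccc(OCc3ccccc3)c(OCc3ccccc3)c1)[C@@H](OC(C)=O)[C@@H]2c1c(OCc2ccccc2)cc(OCc2ccccc2)c2c1O[C@H](c1ccc(OCc3ccccc3)c(OCc3ccccc3)c1)[C@@H](O)C2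
F6 | step 12 | 8-bromo protected tetramer triol (bromine on C8 of the first unit, otherwise as the protected tetramer triol of the route) | C(c1ccccc1)Oc1cc(OCc2ccccc2)c2c(c1Br)O[C@H](c1ccc(OCc3ccccc3)c(OCc3ccccc3)c1)[C@@H](O)[C@@H]2c1c(OCc2ccccc2)cc(OCc2ccccc2)c2c1O[C@H](c1ccc(OCc3ccccc3)c(OCc3ccccc3)c1)[C@@H](O[C@H](c1ccccc1)[C@H](O)c1ccccc1)[C@@H]2c1c(OCc2ccccc2)cc(OCc2ccccc2)c2c1O[C@H](c1ccc(OCc3ccccc3)c(OCc3ccccc3)c1)[C@@H](O)[C@@H]2c1c(OCc2ccccc2)cc(OCc2ccccc2)c2c1O[C@H](c1ccc(OCc3ccccc3)c(OCc3ccccc3)c1)[C@@H](O)C2
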